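Readings and results come from a simulation with constants of no real substance, noise included.

At late times the isomer of the product is still climbing while the target slows. At 12.0 h the north run reads 38% target beside 8% isomer, and at 10.0 h the south-west run reads 43% beside 15%, each with its scatter.

| flask | substrate | reagent | free catalyst | added ligand | remark | time |
|---|---|---|---|---|---|---|
| north | 0.10 M | 0.95 equiv | 0.1 mol% | 0.32 mM | run made earlier |  |
| south-east | 0.10 M | 1.3 equiv | 0.1 mol% | 0.32 mM | run made earlier |  |
| south-west | 0.10 M | 2.1 equiv | 0.1 mol% | 0.32 mM | run made earlier |  |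
| dusk | 0.10 M | 0.950 equiv (fed, over 5.0 h) | 0.1 mol% | 0.32 mM | all else is in the flask from the start; the feed brings no volume worth counting | 12 h |
| spring | 0.10 M (fed, over 5.0 h) | 0.950 equiv | 0.1 mol% | 0.32 mM | all else is in the flask from the start; the feed brings no volume worth counting | 12 h |
| midnight | 0.10 M | 0.950 equiv | 0.1 mol% | 0.32 mM | everything together at the start | 12 h |

| run | time / h | target / % | isomer of the product / % | substrate / % |
|---|---|---|---|---|
| north | 1.50 | 12 | 3 | 90 |
| north | 3.00 | 17 | 0 | 79 |
| north | 5.00 | 27 | 7 | 70 |
| north | 6.00 | 28 | 4 | 68 |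
| north | 8.00 | 33 | 7 | 60 |
| north | 10.0 | 36 | 5 | 57 |
| north | 12.0 | 38 | 8 | 51 |
| south-east | 1.33 | 12 | 2 | 89 |
| south-east | 3.00 | 20 | 3 | 77 |
| south-east | 4.00 | 26 | 4 | 73 |
| south-east | 6.00 | 30 | 4 | 62 |
| south-east | 8.00 | 38 | 7 | 56 |
| south-east | 10.0 | 40 | 11 | 50 |
| south-west | 0.833 | 9 | 2 | 90 |
| south-west | 1.33 | 13 | 0 | 83 |
| south-west | 2.00 | 19 | 0 | 77 |
| south-west | 2.50 | 24 | 1 | 75 |
| south-west | 4.00 | 32 | 6 | 66 |
| south-west | 6.00 | 39 | 9 | 55 |
| south-west | 10.0 | 43 | 15 | 43 |

(scatter of a reading: 1.5 percentage points)



* the flask that comes out highest in share of target in target plus isomer of the product, or "all alike" when all lie within 1.5 percentage points (dusk / spring / midnight / all alike)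
* share of target in target plus isomer of the product at the end, dusk
* share of target in target plus isomer of the product at the end, spring
* share of target in target plus isomer of the product at the end, midnight

Suppose the isomer grows from the target at a steady fraction per hour. The age of the target is then the area under its curve, taken on straight legs, divided by its last value, which in the north run reads 7.76 h. Isomer over target, divided by that age, gives 0.0271 h⁻¹, the isomer clock, a pseudo-first-order constant for target turning into isomer. The share of target is one over one plus clock times age, so midnight, on the north recipe, reads 82.6%.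

Turn the question round. For the flasks to count as equal, with the clock held, a fed flask's age has to lie within 0.811 h of the north age. A feed over 5.0 h brings its charge in 2.50 h late on average, more than that margin. This reckoning, separate from the forecast, gives 87.5% for either fed flask and cannot part them.

The forecast gives 87.5% for dusk, 86.5% for spring and 84% for midnight, and names dusk highest, since “Dusk also keeps reagent low early”.

The simulation gives 82.6% for dusk, 87.4% for spring and 80.3% for midnight, so spring comes out highest.

    catalyst intermediate C → free catalyst + target (k = 5400 h⁻¹)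
    target + free catalyst ⇌ isomer of the product + free catalyst, rate k2*[free catalyst]*[target] forward; the back reaction follows from the equilibrium constant (K = 2.50, k = 5300 M⁻¹ h⁻¹)
    reagent + catalyst intermediate A ⇌ catalyst intermediate B (K = 4.70 M⁻¹, k = 74000 M⁻¹ h⁻¹)
    catalyst intermediate B ⇌ catalyst intermediate C (K = 0.410, k = 360 h⁻¹)
    free catalyst + added ligand ⇌ idle complex (K = 1.60 × 10⁵ M⁻¹, k = 2900 M⁻¹ h⁻¹)
    substrate + free catalyst → catalyst intermediate A (k = 8200 M⁻¹ h⁻¹)
    target + catalyst intermediate C → spent catalyst (k = 0.370 M⁻¹ h⁻¹)

The target ages in spring, 6.57 h, and dusk, 6.40 h, lie close, but the clock reads 0.0219 h⁻¹ in spring and 0.0329 h⁻¹ in dusk, beside 0.0271 h⁻¹ from north. At the end of the feed, at 5.00 h, free catalyst stands lower in spring, at 3.83% of the catalyst charged, than in dusk, at 8.28%, and at 5.07 h the target's half-life in spring by the forward isomer step is 34 h. The neighbour flask like spring with 0.06 mol% of free catalyst, taken at spring's age, has a clock of 0.0123 h⁻¹ and ends at 92.5%.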